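**Assumption:** the target has no stereocentres (planar flavone), so "single enantiomer" needs no stereocontrol; the route gives the one achiral compound.

## Retrosynthetic overview

1. Target 13 ⇐ one-pot Lewis-acid deprotection (4'-OBn and the chelated 5-OMe) of 4'-benzyloxy-3,5,7,8,2'-pentamethoxyflavone 11.
2. 11 ⇐ cyclodehydration (O1–C2) of β-diketone 10 ⇐ Baker–Venkataraman acyl shift (C2–C3) of aryl ester 9; the 3-OMe comes in with the ω-methoxy ketone.
3. 9 ⇐ phenol 4 + acid 7 (the 4-OBn-2-OMe B ring).
4. 4 ⇐ Friedel–Crafts acylation with ortho-demethylation of 1,2,3,5-tetramethoxybenzene 1 by methoxyacetyl chloride 2; 7 ⇐ benzylation and saponification of methyl 4-hydroxy-2-methoxybenzoate 5.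
5. Rings A and B are bought; only the pyranone C ring is built, last.

## Route

Step 1
Reactants: 1 1,2,3,5-tetramethoxybenzene; 2 methoxyacetyl chloride
Product: 4 1-(2-hydroxy-3,4,6-trimethoxyphenyl)-2-methoxyethan-1-one, via tetramethoxyphenyl ketone 3 (not isolated)
Conditions: AlCl3 (2.5 equiv), Et2O, 0 °C → rt, 24 h; ice/dil. HCl
Reagents that add atoms: none
Why: Friedel–Crafts acylation at the only type of ring C–H of 1, then AlCl3-chelation-driven cleavage of the more crowded ortho methoxy (the one flanked by C=O and OMe), as in the known acetyl chloride case.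

Step 2
Reactants: 5 methyl 4-hydroxy-2-methoxybenzoate
Product: 7 4-(benzyloxy)-2-methoxybenzoic acid, via methyl 4-(benzyloxy)-2-methoxybenzoate 6 (not isolated)
Conditions: BnBr, K2CO3, DMF, 60 °C; then 2 M aq. NaOH, MeOH, 70 °C; HCl to pH 2
Reagents that add atoms: benzyl bromide BrCc1ccccc1; sodium hydroxide [Na+].[OH-]
Why: Williamson O-benzylation of the only phenol followed by saponification of the methyl ester in the same pot.

Step 3
Reactants: 7 4-(benzyloxy)-2-methoxybenzoic acid; 4 1-(2-hydroxy-3,4,6-trimethoxyphenyl)-2-methoxyethan-1-one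
Product: 9 2-(methoxyacetyl)-3,5,6-trimethoxyphenyl 4-(benzyloxy)-2-methoxybenzoate, via 4-(benzyloxy)-2-methoxybenzoyl chloride 8 (not isolated)
Conditions: (COCl)2, cat. DMF, CH2Cl2, 0 °C → rt, evaporate; then 4, pyridine, DMAP (0.2 equiv), CH2Cl2, rt → 40 °C
Reagents that add atoms: none
Why: DMAP-catalysed O-acylation of the hindered, hydrogen-bonded phenol by the acid chloride; 4 has no other acylable group.

Step 4
Reactants: 9 2-(methoxyacetyl)-3,5,6-trimethoxyphenyl 4-(benzyloxy)-2-methoxybenzoate
Product: 11 2-[4-(benzyloxy)-2-methoxyphenyl]-3,5,7,8-tetramethoxy-4H-chromen-4-one, via β-diketone 10 (not isolated)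
Conditions: LiHMDS (2.5 equiv), THF, −78 °C → rt; AcOH quench, evaporate; then AcOH, cat. H2SO4 (1% v/v), 80 °C, 1 h
Reagents that add atoms: none
Why: Baker–Venkataraman rearrangement (the α-methoxy ketone enolate takes the aroyl group from the neighbouring ester) and acid cyclodehydration of the freed phenol onto the aryl ketone; the transient CH(OMe) centre of 10 becomes sp2.

Step 5
Reactants: 11 2-[4-(benzyloxy)-2-methoxyphenyl]-3,5,7,8-tetramethoxy-4H-chromen-4-one
Product: 13 5,4'-dihydroxy-3,7,8,2'-tetramethoxyflavone, via 4'-hydroxy-3,5,7,8,2'-pentamethoxyflavone 12 (not isolated)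
Conditions: BCl3 (1 M in CH2Cl2, 5 equiv), C6HMe5 (3 equiv), CH2Cl2, −78 °C (1 h) → 0 °C (2 h); MeOH, then dil. aq. HCl
Reagents that add atoms: none
Why: BCl3 with a cation scavenger cleaves the aryl benzyl ether at −78 °C, and on warming removes only the methyl ether peri to the C4 carbonyl (six-membered boron chelate); the unchelated 3-, 7-, 8- and 2'-OMe groups stay.

## Compound list

1 | 1,2,3,5-tetramethoxybenzene | COc1cc(OC)c(OC)c(OC)c1 | starting material
2 | methoxyacetyl chloride | COCC(Cl)=O | starting material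
3 | 2-methoxy-1-(2,3,4,6-tetramethoxyphenyl)ethan-1-one | COCC(=O)c1c(OC)cc(OC)c(OC)c1OC | intermediate (not isolated)
4 | 1-(2-hydroxy-3,4,6-trimethoxyphenyl)-2-methoxyethan-1-one | COCC(=O)c1c(OC)cc(OC)c(OC)c1O | intermediate
5 | methyl 4-hydroxy-2-methoxybenzoate | COC(=O)c1ccc(O)cc1OC | starting material
6 | methyl 4-(benzyloxy)-2-methoxybenzoate | COC(=O)c1ccc(OCc2ccccc2)cc1OC | intermediate (not isolated)
7 | 4-(benzyloxy)-2-methoxybenzoic acid | OC(=O)c1ccc(OCc2ccccc2)cc1OC | intermediate
8 | 4-(benzyloxy)-2-methoxybenzoyl chloride | ClC(=O)c1ccc(OCc2ccccc2)cc1OC | intermediate (not isolated)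
9 | 2-(methoxyacetyl)-3,5,6-trimethoxyphenyl 4-(benzyloxy)-2-methoxybenzoate | COCC(=O)c1c(OC)cc(OC)c(OC)c1OC(=O)c1ccc(OCc2ccccc2)cc1OC | intermediate
10 | 1-[4-(benzyloxy)-2-methoxyphenyl]-3-(2-hydroxy-3,4,6-trimethoxyphenyl)-2-methoxypropane-1,3-dione (racemic at C2, enolisable) | COC(C(=O)c1c(OC)cc(OC)c(OC)c1O)C(=O)c1ccc(OCc2ccccc2)cc1OC | intermediate (not isolated)
11 | 2-[4-(benzyloxy)-2-methoxyphenyl]-3,5,7,8-tetramethoxy-4H-chromen-4-one | COc1cc(OCc2ccccc2)ccc1-c1oc2c(OC)c(OC)cc(OC)c2c(=O)c1OC | intermediate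
12 | 2-(4-hydroxy-2-methoxyphenyl)-3,5,7,8-tetramethoxy-4H-chromen-4-one (present as its O-boron species) | COc1cc(O)ccc1-c1oc2c(OC)c(OC)cc(OC)c2c(=O)c1OC | intermediate (not isolated)
13 | 5-hydroxy-2-(4-hydroxy-2-methoxyphenyl)-3,7,8-trimethoxy-4H-chromen-4-one (5,4'-dihydroxy-3,7,8,2'-tetramethoxyflavone) | COc1cc(O)ccc1-c1oc2c(OC)c(OC)cc(O)c2c(=O)c1OC | target

## Step count and risks

Total steps: 5. Longest linear sequence: 4 steps (1 → 4 → 9 → 11 → 13, or equally 5 → 7 → 9 → 11 → 13).

**Step 1 (most likely to fail).** The methoxyacetyl acylium ion can lose CO under AlCl3 and alkylate the ring instead, and the demethylation must stop at the single crowded ortho methoxy. Fallback: set out from 1 and lithiate it at the same ring position (n-BuLi, TMEDA, THF, 0 °C; the C–H lies between two OMe groups) to give (2,3,4,6-tetramethoxyphenyl)lithium F1. Acylate this with the Weinreb amide N,2-dimethoxy-N-methylacetamide, which gives ketone 3, now isolated. The route is rejoined at 3, which is then converted to 4 as a separate operation with AlCl3 in MeCN at rt. This replaces electrophilic acylation by directed ortho-metalation, so no acylium ion is ever formed.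

**Step 4.** The α-methoxy, doubly ortho-substituted diketone may rearrange or cyclise sluggishly, and the benzyl ether may be partly lost in hot acid. Any debenzylated product is 12, which step 5 also converts to 13. Fallback: set out from 7 and dehydrate it with DCC in CH2Cl2 to 4-(benzyloxy)-2-methoxybenzoic anhydride F2. Heat 4 with F2 and Et3N at 165 °C (Allan–Robinson condensation, triethylamine variant), then briefly treat with aqueous-methanolic KOH to destroy excess anhydride. This gives 11 directly by thermal C-aroylation and ring closure in one operation and comes back to the route at 11.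

**Step 5.** Excess BCl3 or over-warming could also cleave the 3-OMe or the crowded 8-OMe, or the benzyl cation could C-benzylate ring A. Fallback: set out from 11 and remove only the chelated 5-methyl with AlBr3 in MeCN at 0 °C → rt, which leaves the benzyl ether and gives 2-[4-(benzyloxy)-2-methoxyphenyl]-5-hydroxy-3,7,8-trimethoxy-4H-chromen-4-one F3. Then hydrogenolyse the benzyl ether (H2 1 atm, 10% Pd/C, EtOAc–MeOH, rt), coming back to the route at 13. This splits the two deprotections into orthogonal steps and removes benzyl without any Lewis acid.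

## Further compounds

F1 | step 1 | (2,3,4,6-tetramethoxyphenyl)lithium | [Li]c1c(OC)cc(OC)c(OC)c1OC
F2 | step 4 | 4-(benzyloxy)-2-methoxybenzoic anhydride | COc1cc(OCc2ccccc2)ccc1C(=O)OC(=O)c1ccc(OCc2ccccc2)cc1OC
F3 | step 5 | 2-[4-(benzyloxy)-2-methoxyphenyl]-5-hydroxy-3,7,8-trimethoxy-4H-chromen-4-one | COc1cc(OCc2ccccc2)ccc1-c1oc2c(OC)c(OC)cc(O)c2c(=O)c1OC
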